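## Retrosynthetic overview

Decalin numbering: C3 aryloxy carbon, C5 ring-fusion CH, C7 carbinol-bearing CH, C9 the transient second carbonyl, C10 angular-methyl carbon; ring A = C1–C5 and C10, ring B = C5–C10. The plan rests on the 1,4 relation of C10 and C7 across ring B. With carbonyls at C5 and C9, a 2-methyl-2-(3-oxobutyl)cyclohexane-1,3-dione carrying the C7 group cis to the methyl has a mirror plane through C10 and C7 and is meso.
Disconnections: the C3–O aryl ether by SNAr of the C3 alkoxide on 3-bromo-4-fluorobenzaldehyde; the biaryl bond by Suzuki coupling; the para allyl group from the formyl group (CH2OH, CH2Br, vinyl coupling). The C3 carbinol comes from the trans-decal-3-one, the trans fusion from Li/NH3 on the enone, and the C9 oxygen is removed by Barton–McCombie deoxygenation.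
Ring order: ring B is bought as the cyclohexane-1,3-dione, ring A is closed by the (S)-proline aldol condensation of the meso triketone (C4–C5 bond, C10 and C7 fixed together), and the two bought arenes are joined last.

Key step: step 5

Remark: the target is read as (3R,5S,7R,10S) in this numbering, i.e. trans-fused (5α-H), 10-methyl and 7-(2-hydroxypropan-2-yl) both β, 3-aryloxy α (axial), 3-methyl β (equatorial); β is the face of the angular methyl. TES = triethylsilyl, TIPS = triisopropylsilyl.

## Route

Step 1
Reactants: 1 methyl 3,5-dioxocyclohexane-1-carboxylate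
Product: 2 methyl 4-methyl-3,5-dioxocyclohexane-1-carboxylate (enolic; no fixed stereocentre)
Conditions: NaOMe (1.05 equiv), MeI (1.5 equiv), MeOH, 65 °C; then acidify
Reagents that add atoms: iodomethane, CI
Why: C-alkylation of the sodium enolate of a cyclic 1,3-dione with iodomethane in a protic solvent is the classical C-methylation of dihydroresorcinols and places the methyl on the carbon between the carbonyls, methoxide leaving the methyl ester unchanged.

Step 2
Reactants: 2 methyl 4-methyl-3,5-dioxocyclohexane-1-carboxylate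
Product: 3 5-(2-hydroxypropan-2-yl)-2-methylcyclohexane-1,3-dione
Conditions: MeMgBr (5 equiv), THF, 0 °C → rt; aq. NH4Cl, then pH 4
Reagents that add atoms: methylmagnesium bromide, C[Mg]Br
Why: Grignard addition to an ester, in which the first equivalent deprotonates the acidic dione to an enolate that resists addition, so the excess reagent should add twice to the ester only and give the tertiary carbinol.

Step 3
Reactants: 3 5-(2-hydroxypropan-2-yl)-2-methylcyclohexane-1,3-dione
Product: 5 2-methyl-5-[2-(triethylsilyloxy)propan-2-yl]cyclohexane-1,3-dione, via bis-silyl enol ether 4 (not isolated)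
Conditions: TESOTf (2.4 equiv), 2,6-lutidine (3.5 equiv), CH2Cl2, −78 → 0 °C; aq. citric acid work-up
Reagents that add atoms: triethylsilyl trifluoromethanesulfonate, CC[Si](CC)(CC)OS(=O)(=O)C(F)(F)F
Why: Silyl triflate with 2,6-lutidine is the standard silylation of a tertiary alcohol; the enol oxygen is silylated too, but this vinylogous silyl ester should hydrolyse in the mildly acidic work-up while the tertiary TES ether stays.

Step 4
Reactants: 5 2-methyl-5-[2-(triethylsilyloxy)propan-2-yl]cyclohexane-1,3-dione; 6 methyl vinyl ketone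
Product: 7 meso cis-2-methyl-2-(3-oxobutyl)-5-[2-(triethylsilyloxy)propan-2-yl]cyclohexane-1,3-dione (methyl and C5 substituent on the same ring face)
Conditions: Et3N (0.2 equiv), MeCN, rt
Reagents that add atoms: none
Why: Amine-catalysed Michael addition of a 2-alkyl-1,3-dione to an enone creates the quaternary carbon C10; because the reacting carbon is nearly planar and the C7 group is remote, only a modest facial preference is expected, both meso diastereomers should form, and 7 (assigned by NOE or X-ray analysis) is separated from the trans isomer by chromatography or crystallisation.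

Step 5
Reactants: 7 meso cis-triketone
Product: 9 (7S,10S)-10-methyl-7-[2-(triethylsilyloxy)propan-2-yl]-Δ4-octalin-3,9-dione (10-methyl and 7-substituent both β), via cis-fused ketol 8 (not isolated)
Conditions: (S)-proline (0.3 equiv), DMSO, 25 → 40 °C
Reagents that add atoms: none
Why: (S)-Proline condenses with the side-chain methyl ketone to its enamine, whose carbon C4 adds to one of the two enantiotopic ring carbonyls (C5) while the carboxylic acid hydrogen-bonds to that carbonyl; hydrolysis gives ketol 8, which loses water to enone 9. The closest known reaction is the Hajos–Parrish–Eder–Sauer–Wiechert cyclisation of 2-methyl-2-(3-oxobutyl)cyclohexane-1,3-diones. Ring A closes by a 6-(enolendo)-exo-trig aldol addition. C10 is fixed by the catalyst-controlled choice between the enantiotopic carbonyls, (S)-proline being expected to give the (S) quaternary carbon as in the unsubstituted series, and C7 is fixed in the same event because its cis relation to the methyl is already built into the meso substrate. The step needs enantiotopic-group selectivity only: the C7 substituent lies on the mirror plane, remote from both carbonyls, and as an equatorial anchor it should hold the methyl axial and the oxobutyl chain equatorial, so both carbonyls remain equally accessible and the catalyst decides. Chemoselectivity follows the parent case, since only the methyl-side enamine of the side-chain ketone can reach a ring carbonyl through an unstrained six-membered transition state.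

Step 6
Reactants: 9 enedione
Product: 10 (7S,9S,10S)-9β-hydroxy-10-methyl-7-[2-(triethylsilyloxy)propan-2-yl]-Δ4-octalin-3-one
Conditions: NaBH4 (0.3 equiv), EtOH, −10 °C
Reagents that add atoms: none
Why: Borohydride 1,2-reduction should take the saturated C9 ketone much faster than the conjugated C3 enone, hydride arriving anti to the axial angular methyl to give the equatorial 9β-alcohol, a centre that is removed later.

Step 7
Reactants: 10 hydroxy enone
Product: 11 (5S,7S,9S,10S)-9β-hydroxy-10-methyl-7-[2-(triethylsilyloxy)propan-2-yl]-trans-decalin-3-one (5α-H)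
Conditions: Li (4 equiv), NH3(l)/THF, −78 °C; then solid NH4Cl
Reagents that add atoms: none
Why: Dissolving-metal reduction of a 10-methyl-4-en-3-one proceeds through a β-carbanion that is protonated axially at C5, which should give the trans ring fusion (H anti to the angular methyl), the enolate protecting C3 from over-reduction until the quench.

Step 8
Reactants: 11 hydroxy decalone
Product: 12 9β-O-(imidazol-1-ylthiocarbonyl) derivative of 11
Conditions: 1,1'-thiocarbonyldiimidazole (2 equiv), DMAP (0.2 equiv), ClCH2CH2Cl, 70 °C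
Reagents that add atoms: 1,1'-thiocarbonyldiimidazole, S=C(n1ccnc1)n1ccnc1
Why: Thioacylation of the secondary alcohol under neutral conditions prepares the Barton–McCombie substrate without enolising the C3 ketone or touching the silyl ether.

Step 9
Reactants: 12 thiocarbonyl imidazolide
Product: 13 (5S,7R,10S)-10-methyl-7-[2-(triethylsilyloxy)propan-2-yl]-trans-decalin-3-one
Conditions: Bu3SnH (2 equiv), AIBN (0.2 equiv), toluene, 110 °C
Reagents that add atoms: none
Why: Barton–McCombie deoxygenation, in which the stannyl radical adds to sulfur, the C9–O bond fragments to a secondary radical that has no alkene within reach (the enone was reduced first to exclude a homoallyl radical rearrangement) and this radical abstracts hydrogen from the stannane.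

Step 10
Reactants: 13 trans-decal-3-one
Product: 14 (3R,5S,7R,10S)-3,10-dimethyl-7-[2-(triethylsilyloxy)propan-2-yl]-trans-decalin-3-ol (3α-OH axial, 3β-methyl equatorial)
Conditions: MeLi, ClTi(OiPr)3, Et2O, −40 → 0 °C (gives MeTi(OiPr)3, 2 equiv); then 13, 0 °C → rt; aq. NH4Cl
Reagents that add atoms: methyltitanium triisopropoxide, C[Ti](OC(C)C)(OC(C)C)OC(C)C (made in the flask from methyllithium, [Li]C, and ClTi(OiPr)3, CC(C)O[Ti](Cl)(OC(C)C)OC(C)C)
Why: 1,2-Addition of a bulky, non-basic methyl organometallic to the conformationally locked cyclohexanone should occur from the equatorial direction, placing the new methyl equatorial (β) and the hydroxyl axial (α) as C3 requires, the minor epimer being removable by chromatography.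

Step 11
Reactants: 14 tertiary alcohol; 15 3-bromo-4-fluorobenzaldehyde
Product: 17 3-bromo-4-{[(3R,5S,7R,10S)-3,10-dimethyl-7-[2-(triethylsilyloxy)propan-2-yl]-trans-decalin-3α-yl]oxy}benzaldehyde, via potassium alkoxide 16 (not isolated)
Conditions: KH (1.1 equiv), THF, 0 °C → rt; then 15 (1.5 equiv), 18-crown-6 (0.2 equiv), 0 → 40 °C
Reagents that add atoms: none
Why: Nucleophilic aromatic substitution by addition–elimination, the alkoxide attacking the fluorine-bearing carbon activated by the para formyl group and the ortho bromine, so the tertiary C3–O bond is never broken and the C3 configuration is kept.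

Step 12
Reactants: 18 4-bromophenol; 19 allyl bromide
Product: 20 1-(allyloxy)-4-bromobenzene
Conditions: K2CO3, acetone, 56 °C
Reagents that add atoms: none
Why: Williamson ether synthesis of a phenoxide with an allylic bromide.

Step 13
Reactants: 20 1-(allyloxy)-4-bromobenzene
Product: 21 2-allyl-4-bromophenol
Conditions: N,N-diethylaniline, 200 °C
Reagents that add atoms: none
Why: Aromatic Claisen rearrangement ([3,3] shift, then tautomerisation) delivers the allyl group to the free ortho position, the para position being blocked by bromine.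

Step 14
Reactants: 21 2-allyl-4-bromophenol
Product: 22 (2-allyl-4-bromophenoxy)triisopropylsilane
Conditions: TIPSCl, imidazole, DMF, 40 °C
Reagents that add atoms: chlorotriisopropylsilane, CC(C)[Si](Cl)(C(C)C)C(C)C
Why: Silylation of the phenol gives an ether that should withstand the organolithium, the aqueous base of the coupling and the later reduction, bromination and Stille steps, and that falls to fluoride at the end.

Step 15
Reactants: 22 (2-allyl-4-bromophenoxy)triisopropylsilane
Product: 24 2-[3-allyl-4-(triisopropylsilyloxy)phenyl]-4,4,5,5-tetramethyl-1,3,2-dioxaborolane, via aryllithium 23 (not isolated)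
Conditions: n-BuLi, THF, −78 °C; then 2-isopropoxy-4,4,5,5-tetramethyl-1,3,2-dioxaborolane, −78 °C → rt; aq. NH4Cl
Reagents that add atoms: 2-isopropoxy-4,4,5,5-tetramethyl-1,3,2-dioxaborolane, CC(C)OB1OC(C)(C)C(C)(C)O1
Why: Bromine–lithium exchange is faster than any deprotonation at −78 °C, and borylation of the aryllithium gives the pinacol boronate without exposing the allyl group to a palladium hydride.

Step 16
Reactants: 17 aryl bromide; 24 aryl boronate
Product: 25 biaryl aldehyde: 4-(decalin-3α-yloxy)-3-[3-allyl-4-(triisopropylsilyloxy)phenyl]benzaldehyde (decalin part as in 17)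
Conditions: Pd(OAc)2 (5 mol%), SPhos (10 mol%), K3PO4, toluene/H2O, 80 °C
Reagents that add atoms: none
Why: Suzuki–Miyaura coupling, in which the electron-poor aryl bromide adds oxidatively with ease and the bulky dialkylbiarylphosphine copes with the ortho tertiary alkoxy group, while aldehyde, silyl ethers and allyl group are tolerated.

Step 17
Reactants: 25 biaryl aldehyde
Product: 26 the corresponding benzylic alcohol (CH2OH in place of CHO)
Conditions: NaBH4, THF/MeOH, 0 °C
Reagents that add atoms: none
Why: Hydride reduction of an aromatic aldehyde to the benzylic alcohol.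

Step 18
Reactants: 26 benzylic alcohol
Product: 27 the corresponding benzylic bromide (CH2Br), used directly
Conditions: CBr4, PPh3, CH2Cl2, 0 °C
Reagents that add atoms: tetrabromomethane, BrC(Br)(Br)Br
Why: Appel bromination converts the benzylic alcohol under essentially neutral conditions that should spare the acid-labile tertiary alkyl aryl ether and both silyl ethers.

Step 19
Reactants: 27 benzylic bromide
Product: 28 bis-silyl ether of the target (both allyl groups in place; TES on the carbinol, TIPS on the phenol)
Conditions: tributyl(vinyl)stannane, Pd(PPh3)4 (5 mol%), toluene, 80 °C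
Reagents that add atoms: tributyl(vinyl)stannane, C=C[Sn](CCCC)(CCCC)CCCC
Why: Stille coupling of a benzylic bromide with a vinylstannane forms the benzyl–vinyl bond, that is the second allyl group, without base.

Step 20
Reactants: 28 bis-silyl ether
Product: 29 target, 4-allyl-2-(3-allyl-4-hydroxyphenyl)phenyl (3R,5S,7R,10S)-7-(2-hydroxypropan-2-yl)-3,10-dimethyl-trans-decalin-3α-yl ether
Conditions: TBAF (4 equiv), THF, 0 → 45 °C; aq. NH4Cl
Reagents that add atoms: none
Why: Fluoride cleaves both silicon–oxygen bonds (the aryl silyl ether fast, the tertiary alkyl one on warming) under non-acidic conditions, so the tertiary alkyl aryl ether and the tertiary alcohol are not ionised.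

## Compound list

1 | methyl 3,5-dioxocyclohexane-1-carboxylate | COC(=O)C1CC(=O)CC(=O)C1 | starting material
2 | methyl 4-methyl-3,5-dioxocyclohexane-1-carboxylate | COC(=O)C1CC(=O)C(C)C(=O)C1 | intermediate
3 | 5-(2-hydroxypropan-2-yl)-2-methylcyclohexane-1,3-dione | CC1C(=O)CC(C(C)(C)O)CC1=O | intermediate
4 | 2-methyl-3-(triethylsilyloxy)-5-[2-(triethylsilyloxy)propan-2-yl]cyclohex-2-en-1-one (racemic) | CC1=C(O[Si](CC)(CC)CC)CC(C(C)(C)O[Si](CC)(CC)CC)CC1=O | intermediate (not isolated)
5 | 2-methyl-5-[2-(triethylsilyloxy)propan-2-yl]cyclohexane-1,3-dione | CC1C(=O)CC(C(C)(C)O[Si](CC)(CC)CC)CC1=O | intermediate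
6 | methyl vinyl ketone | CC(=O)C=C | starting material
7 | meso cis-2-methyl-2-(3-oxobutyl)-5-[2-(triethylsilyloxy)propan-2-yl]cyclohexane-1,3-dione | CC(=O)CC[C@]1(C)C(=O)C[C@@H](C(C)(C)O[Si](CC)(CC)CC)CC1=O | intermediate
8 | cis-fused ketol, 5β-hydroxy-10β-methyl-7β-[2-(triethylsilyloxy)propan-2-yl]decalin-3,9-dione | O=C1CC[C@]2(C)C(=O)C[C@@H](C(C)(C)O[Si](CC)(CC)CC)C[C@]2(O)C1 | intermediate (not isolated)
9 | (7S,10S)-10-methyl-7-[2-(triethylsilyloxy)propan-2-yl]-Δ4-octalin-3,9-dione | O=C1CC[C@]2(C)C(=O)C[C@@H](C(C)(C)O[Si](CC)(CC)CC)CC2=C1 | intermediate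
10 | (7S,9S,10S)-9β-hydroxy-10-methyl-7-[2-(triethylsilyloxy)propan-2-yl]-Δ4-octalin-3-one | O=C1CC[C@]2(C)[C@@H](O)C[C@@H](C(C)(C)O[Si](CC)(CC)CC)CC2=C1 | intermediate
11 | (5S,7S,9S,10S)-9β-hydroxy-10-methyl-7-[2-(triethylsilyloxy)propan-2-yl]-trans-decalin-3-one | O=C1CC[C@]2(C)[C@@H](O)C[C@@H](C(C)(C)O[Si](CC)(CC)CC)C[C@H]2C1 | intermediate
12 | 9β-O-(imidazol-1-ylthiocarbonyl) derivative of 11 | O=C1CC[C@]2(C)[C@@H](OC(=S)n3ccnc3)C[C@@H](C(C)(C)O[Si](CC)(CC)CC)C[C@H]2C1 | intermediate
13 | (5S,7R,10S)-10-methyl-7-[2-(triethylsilyloxy)propan-2-yl]-trans-decalin-3-one | O=C1CC[C@]2(C)CC[C@@H](C(C)(C)O[Si](CC)(CC)CC)C[C@H]2C1 | intermediate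
14 | (3R,5S,7R,10S)-3,10-dimethyl-7-[2-(triethylsilyloxy)propan-2-yl]-trans-decalin-3-ol (3α-OH) | O[C@]1(C)CC[C@]2(C)CC[C@@H](C(C)(C)O[Si](CC)(CC)CC)C[C@H]2C1 | intermediate
15 | 3-bromo-4-fluorobenzaldehyde | O=Cc1ccc(F)c(Br)c1 | starting material
16 | potassium alkoxide of 14 | [K+].[O-][C@]1(C)CC[C@]2(C)CC[C@@H](C(C)(C)O[Si](CC)(CC)CC)C[C@H]2C1 | intermediate (not isolated)
17 | 3-bromo-4-(decalin-3α-yloxy)benzaldehyde (decalin as in 14) | O=Cc1ccc(O[C@]2(C)CC[C@]3(C)CC[C@@H](C(C)(C)O[Si](CC)(CC)CC)C[C@H]3C2)c(Br)c1 | intermediate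
18 | 4-bromophenol | Oc1ccc(Br)cc1 | starting material
19 | allyl bromide | C=CCBr | starting material
20 | 1-(allyloxy)-4-bromobenzene | C=CCOc1ccc(Br)cc1 | intermediate
21 | 2-allyl-4-bromophenol | C=CCc1cc(Br)ccc1O | intermediate
22 | (2-allyl-4-bromophenoxy)triisopropylsilane | C=CCc1cc(Br)ccc1O[Si](C(C)C)(C(C)C)C(C)C | intermediate
23 | [3-allyl-4-(triisopropylsilyloxy)phenyl]lithium | [Li]c1ccc(O[Si](C(C)C)(C(C)C)C(C)C)c(CC=C)c1 | intermediate (not isolated)
24 | 2-[3-allyl-4-(triisopropylsilyloxy)phenyl]-4,4,5,5-tetramethyl-1,3,2-dioxaborolane | CC1(C)OB(OC1(C)C)c1ccc(O[Si](C(C)C)(C(C)C)C(C)C)c(CC=C)c1 | intermediate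
25 | biaryl aldehyde | O=Cc1ccc(O[C@]2(C)CC[C@]3(C)CC[C@@H](C(C)(C)O[Si](CC)(CC)CC)C[C@H]3C2)c(-c2ccc(O[Si](C(C)C)(C(C)C)C(C)C)c(CC=C)c2)c1 | intermediate
26 | biaryl benzylic alcohol | OCc1ccc(O[C@]2(C)CC[C@]3(C)CC[C@@H](C(C)(C)O[Si](CC)(CC)CC)C[C@H]3C2)c(-c2ccc(O[Si](C(C)C)(C(C)C)C(C)C)c(CC=C)c2)c1 | intermediate
27 | biaryl benzylic bromide | BrCc1ccc(O[C@]2(C)CC[C@]3(C)CC[C@@H](C(C)(C)O[Si](CC)(CC)CC)C[C@H]3C2)c(-c2ccc(O[Si](C(C)C)(C(C)C)C(C)C)c(CC=C)c2)c1 | intermediate
28 | bis-silyl ether of the target | C=CCc1ccc(O[C@]2(C)CC[C@]3(C)CC[C@@H](C(C)(C)O[Si](CC)(CC)CC)C[C@H]3C2)c(-c2ccc(O[Si](C(C)C)(C(C)C)C(C)C)c(CC=C)c2)c1 | intermediate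
29 | target CNP0342687.1 | C=CCc1ccc(O[C@]2(C)CC[C@]3(C)CC[C@@H](C(C)(C)O)C[C@H]3C2)c(-c2ccc(O)c(CC=C)c2)c1 | target

## Step count and risks

Total steps: 20. Longest linear sequence: 16 (steps 1–11 and 16–20); steps 12–15 make the boronate 24 as a side branch.

**Step 5 (key step).** The catalyst may discriminate the two enantiotopic carbonyls only partly, or the cyclisation may stall at the ketol.
Fallback, from 7 back to 10: 7 is cyclised without asymmetric induction (pyrrolidine, AcOH, toluene, aldol condensation) to the racemic enedione F5. NaBH4 as in step 6 gives the racemic hydroxy enone F6. Acylation with (1S)-camphanic chloride (pyridine, DMAP) gives two diastereomeric esters, the camphanate of 10 F7 and the camphanate of ent-10 F8, which are separated by chromatography or crystallisation. Methanolysis of F7 (K2CO3, MeOH) returns 10.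

**Step 4.** The Michael acceptor may enter mainly on the ring face syn to the C5 substituent, so the unwanted trans meso isomer predominates.
Fallback, from 1 back to 7: the order of the two bond formations at C10 is reversed, so the same facial preference places the methyl, now entering last, cis to the C5 group. Excess MeMgBr on 1 gives 5-(2-hydroxypropan-2-yl)cyclohexane-1,3-dione F1. TESOTf/2,6-lutidine gives the bis-silyl enol ether F2, which is hydrolysed on work-up to 5-[2-(triethylsilyloxy)propan-2-yl]cyclohexane-1,3-dione F3. Michael addition of F3 to 6 (Et3N, MeCN) gives 2-(3-oxobutyl)-5-[2-(triethylsilyloxy)propan-2-yl]cyclohexane-1,3-dione F4. C-methylation of F4 (MeI, K2CO3, acetone) gives 7.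

**Step 11.** The hindered axial tertiary alkoxide may add too slowly to the arene, so that attack on the formyl group (hemiacetal formation, hydride transfer between aldehydes) or elimination takes over.
Fallback, from 14 back to 17: 14 is treated with KHMDS in THF and 3-bromo-4-fluorobenzonitrile, whose nitrile activates more strongly and is not attacked, to give the nitrile ether F9. DIBAL-H (toluene, −78 °C) gives the aluminium aldimine F10, which is hydrolysed on aqueous work-up to 17.

## Further compounds

F1 | step 4 | 5-(2-hydroxypropan-2-yl)cyclohexane-1,3-dione | CC(C)(O)C1CC(=O)CC(=O)C1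
F2 | step 4 | 3-(triethylsilyloxy)-5-[2-(triethylsilyloxy)propan-2-yl]cyclohex-2-en-1-one (racemic) | CC[Si](CC)(CC)OC1=CC(=O)CC(C(C)(C)O[Si](CC)(CC)CC)C1
F3 | step 4 | 5-[2-(triethylsilyloxy)propan-2-yl]cyclohexane-1,3-dione | CC[Si](CC)(CC)OC(C)(C)C1CC(=O)CC(=O)C1
F4 | step 4 | 2-(3-oxobutyl)-5-[2-(triethylsilyloxy)propan-2-yl]cyclohexane-1,3-dione | CC(=O)CCC1C(=O)CC(C(C)(C)O[Si](CC)(CC)CC)CC1=O
F5 | step 5 | racemic enedione (9 and its enantiomer) | O=C1CC[C@]2(C)C(=O)C[C@@H](C(C)(C)O[Si](CC)(CC)CC)CC2=C1.O=C1CC[C@@]2(C)C(=O)C[C@H](C(C)(C)O[Si](CC)(CC)CC)CC2=C1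
F6 | step 5 | racemic hydroxy enone (10 and its enantiomer) | O=C1CC[C@]2(C)[C@@H](O)C[C@@H](C(C)(C)O[Si](CC)(CC)CC)CC2=C1.O=C1CC[C@@]2(C)[C@H](O)C[C@H](C(C)(C)O[Si](CC)(CC)CC)CC2=C1
F7 | step 5 | (1S,4R)-camphanate ester of 10 | O=C1CC[C@]2(C)[C@@H](OC(=O)[C@@]34CC[C@@](C)(C(=O)O3)C4(C)C)C[C@@H](C(C)(C)O[Si](CC)(CC)CC)CC2=C1
F8 | step 5 | (1S,4R)-camphanate ester of ent-10 | O=C1CC[C@@]2(C)[C@H](OC(=O)[C@@]34CC[C@@](C)(C(=O)O3)C4(C)C)C[C@H](C(C)(C)O[Si](CC)(CC)CC)CC2=C1
F9 | step 11 | 3-bromo-4-(decalin-3α-yloxy)benzonitrile (decalin as in 14) | N#Cc1ccc(O[C@]2(C)CC[C@]3(C)CC[C@@H](C(C)(C)O[Si](CC)(CC)CC)C[C@H]3C2)c(Br)c1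
F10 | step 11 | N-(diisobutylaluminio) aldimine of 17 | CC(C)C[Al](CC(C)C)N=Cc1ccc(O[C@]2(C)CC[C@]3(C)CC[C@@H](C(C)(C)O[Si](CC)(CC)CC)C[C@H]3C2)c(Br)c1
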